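**Strategy.** The route rests on cutting the bond between oxolane C5 and its guaiacyl ring (ring B). It exploits two features: ring oxygen O1 lies between two benzylic carbons, and the C3 hydroxyl is anti to the O1–C2 bond, so O1 can be the oxygen of an aryl carbinol and C3–OH the oxygen of a trans-oxirane across C2–C3. The precursor is therefore acyclic: an α-methyl β,γ-epoxy aldehyde carrying ring A. In one operation an aryltitanium adds to the aldehyde (Felkin–Anh, forming C5–aryl and setting C5) and the new hydroxyl opens the oxirane at C2 with inversion (5-endo), closing the oxolane with all four stereocentres in place.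

Key step: step 9

Remark on the chemistry: oxolane numbering is O1, C2 (ring A), C3 (OH, CH3), C4 (CH3), C5 (ring B). The target is (2R,3S,4R,5R), with both aryl groups and both methyl groups on one face and the C3 hydroxyl on the other. 4-Iodo-2-methoxyphenol, methyl (R)-3-hydroxy-2-methylpropanoate and the L-fructose-derived Shi ketone are assumed to be purchasable.

**Step 1**
Reactants: 1 4-iodo-2-methoxyphenol
Product: 2 4-iodo-2-methoxyphenyl pivalate (2,2-dimethylpropanoate)
Conditions: PivCl, Et3N, DMAP (cat.), CH2Cl2, 0 °C → rt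
Reagents that add atoms: pivaloyl chloride, CC(C)(C)C(=O)Cl
Why: DMAP-catalysed O-acylation of the phenol; the hindered, electron-withdrawing pivalate is chosen to survive the aluminium, magnesium and titanium organometallics used later and to lower the donor strength of the para oxygen.

**Step 2**
Reactants: 3 methyl (R)-3-hydroxy-2-methylpropanoate
Product: 4 methyl (R)-3-[(tert-butyldimethylsilyl)oxy]-2-methylpropanoate
Conditions: TBSCl, imidazole, CH2Cl2, rt
Reagents that add atoms: tert-butyldimethylsilyl chloride, CC(C)(C)[Si](C)(C)Cl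
Why: silylation of the primary alcohol under mild base leaves the epimerisable ester α-centre, the future C4, untouched.

**Step 3**
Reactants: 4 methyl (R)-3-[(tert-butyldimethylsilyl)oxy]-2-methylpropanoate
Product: 5 (R)-3-[(tert-butyldimethylsilyl)oxy]-2-methylpropanal
Conditions: iBu2AlH (1.05 equiv), CH2Cl2, −78 °C; aq. potassium sodium tartrate
Reagents that add atoms: none
Why: partial ester reduction, in which the tetrahedral aluminium hemiacetal is stable at −78 °C and gives the aldehyde only on work-up, under non-basic conditions that preserve the α-stereocentre.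

**Step 4**
Reactants: 5 (R)-3-[(tert-butyldimethylsilyl)oxy]-2-methylpropanal
Product: 6 (S)-tert-butyldimethyl[(2-methylbut-3-yn-1-yl)oxy]silane
Conditions: dimethyl (1-diazo-2-oxopropyl)phosphonate, K2CO3, MeOH, 0 °C → rt
Reagents that add atoms: dimethyl (1-diazo-2-oxopropyl)phosphonate, CC(=O)C(=[N+]=[N-])P(=O)(OC)OC
Why: Ohira–Bestmann variant of the Seyferth–Gilbert homologation (diazomethylphosphonate addition, loss of N2, 1,2-shift in the alkylidene carbene) under base mild enough to keep the α-centre, whose descriptor becomes S only through the change in CIP priorities.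

**Step 5**
Reactants: 6 (S)-tert-butyldimethyl[(2-methylbut-3-yn-1-yl)oxy]silane and 2 4-iodo-2-methoxyphenyl pivalate
Product: 8 4-[(1E,3S)-4-[(tert-butyldimethylsilyl)oxy]-2,3-dimethylbut-1-en-1-yl]-2-methoxyphenyl pivalate, via alkenylalane 7 (not isolated)
Conditions: Me3Al (2.2 equiv), Cp2ZrCl2 (0.25 equiv), CH2Cl2, 0 °C → rt; volatiles removed; then 2, Pd(PPh3)4 (5 mol %), ZnCl2 (0.5 equiv), THF, rt
Reagents that add atoms: trimethylaluminium, C[Al](C)C
Why: Negishi zirconium-catalysed carboalumination adds CH3 and Al syn across the alkyne with CH3 on the internal carbon, and the palladium-catalysed cross-coupling of the alkenylalane with the aryl iodide goes with retention, so the E trisubstituted styrene (aryl cis to the new methyl) is formed while the aryl pivalate stays inert.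

**Step 6**
Reactants: 8 4-[(1E,3S)-4-[(tert-butyldimethylsilyl)oxy]-2,3-dimethylbut-1-en-1-yl]-2-methoxyphenyl pivalate
Product: 9 4-[(1E,3S)-4-hydroxy-2,3-dimethylbut-1-en-1-yl]-2-methoxyphenyl pivalate
Conditions: HF·pyridine, pyridine, THF, 0 °C → rt
Reagents that add atoms: none
Why: fluoride-driven cleavage of the primary silyl ether under buffered conditions that leave the aryl ester and the styrene untouched.

**Step 7**
Reactants: 9 4-[(1E,3S)-4-hydroxy-2,3-dimethylbut-1-en-1-yl]-2-methoxyphenyl pivalate
Product: 10 4-[(2S,3S)-3-[(2R)-1-hydroxypropan-2-yl]-3-methyloxiran-2-yl]-2-methoxyphenyl pivalate (trans-oxirane, aryl and hydroxypropyl chain on opposite faces)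
Conditions: L-fructose-derived Shi ketone (1,2:4,5-di-O-isopropylidene-β-L-erythro-2,3-hexodiulo-2,6-pyranose, 30 mol %), Oxone (2KHSO5·KHSO4·K2SO4), K2CO3, Bu4NHSO4, MeCN/dimethoxymethane/aq. Na2B4O7–Na2EDTA buffer, 0 °C
Reagents that add atoms: potassium peroxymonosulfate, [K+].[O-]S(=O)(=O)OO
Why: Shi asymmetric epoxidation, in which the chiral dioxirane transfers oxygen stereospecifically through a spiro transition state (E-alkene to trans-oxirane); the L-fructose-derived ketone is chosen because the D-fructose-derived one gives the (R)-benzylic oxirane carbon with E-aryl alkenes, so reagent control should set both oxirane carbons as S.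

**Step 8**
Reactants: 10 4-[(2S,3S)-3-[(2R)-1-hydroxypropan-2-yl]-3-methyloxiran-2-yl]-2-methoxyphenyl pivalate
Product: 11 4-[(2S,3S)-3-methyl-3-[(2S)-1-oxopropan-2-yl]oxiran-2-yl]-2-methoxyphenyl pivalate
Conditions: Dess–Martin periodinane, NaHCO3, CH2Cl2, 0 °C; used crude at once
Reagents that add atoms: none
Why: Dess–Martin oxidation with solid NaHCO3 avoids both acid (oxirane opening) and amine base (enolisation of the α-stereocentre and β-elimination onto the oxirane).

**Step 9**
Reactants: 11 4-[(2S,3S)-3-methyl-3-[(2S)-1-oxopropan-2-yl]oxiran-2-yl]-2-methoxyphenyl pivalate and 2 4-iodo-2-methoxyphenyl pivalate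
Product: 15 (2R,3S,4R,5R)-2,5-bis[3-methoxy-4-(pivaloyloxy)phenyl]-3,4-dimethyloxolan-3-ol, via arylmagnesium chloride 12 (not isolated), via aryltitanium triisopropoxide 13 (not isolated), via epoxy alcohol 14 (not isolated)
Conditions: 2, iPrMgCl·LiCl, THF, −20 °C; ClTi(OiPr)3, −78 °C; 11, −78 → −20 °C; aq. NH4Cl; crude 14, CSA (10 mol %), CH2Cl2, 0 °C (telescoped, no purification)
Reagents that add atoms: none
Why: Iodine–magnesium exchange of 2 and transmetalation give the non-basic, non-chelating aryltitanium 13, which adds to the aldehyde of 11 in the Felkin–Anh sense (fully substituted oxirane carbon anti to the incoming aryl, attack past H), forming the aryl–C5 bond and the (R)-carbinol of 14; under catalytic acid this hydroxyl attacks the benzylic oxirane carbon from the rear and the oxirane oxygen is released as the C3 tertiary alcohol. The closest known reaction types are the addition of organotitanium triisopropoxides to α-chiral aldehydes and the acid-catalysed cycloetherification of 3,4-epoxy alcohols to 3-hydroxyoxolanes. The oxolane closes in a 5-endo-tet mode (O1–C2 bond formation), preferred over 4-exo attack at the quaternary C3. C5 is controlled by the C4 methyl stereocentre (1,2-induction), C2 by inversion of the (S)-oxirane carbon set in step 7, and C3 and C4 are carried through unchanged, which together should give the all-cis aryl/methyl/methyl/aryl array with the hydroxyl on the opposite face. The step needs Felkin over chelation control and an SN2-like rather than ionising opening: the isopropoxytitanium reagent secures the first, the pivalate on ring A (weaker para-oxygen donation to C2) secures the second, and the same group on ring B keeps the new C5–O1 bond from ionising in acid.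

**Step 10**
Reactants: 15 (2R,3S,4R,5R)-2,5-bis[3-methoxy-4-(pivaloyloxy)phenyl]-3,4-dimethyloxolan-3-ol
Product: 16 (2R,3S,4R,5R)-2,5-bis(4-hydroxy-3-methoxyphenyl)-3,4-dimethyloxolan-3-ol
Conditions: K2CO3, MeOH (degassed), rt; aq. NH4Cl
Reagents that add atoms: none
Why: base-catalysed methanolysis (transesterification) of the two aryl esters, driven by the phenoxide leaving group; no bond to a stereocentre is touched and room temperature avoids quinone-methide-type epimerisation at the p-hydroxybenzylic C2 and C5.

**Compound list**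
1 | 4-iodo-2-methoxyphenol | COc1cc(I)ccc1O | starting material
2 | 4-iodo-2-methoxyphenyl pivalate | COc1cc(I)ccc1OC(=O)C(C)(C)C | intermediate
3 | methyl (R)-3-hydroxy-2-methylpropanoate | C[C@H](CO)C(=O)OC | starting material
4 | methyl (R)-3-[(tert-butyldimethylsilyl)oxy]-2-methylpropanoate | C[C@H](CO[Si](C)(C)C(C)(C)C)C(=O)OC | intermediate
5 | (R)-3-[(tert-butyldimethylsilyl)oxy]-2-methylpropanal | C[C@H](CO[Si](C)(C)C(C)(C)C)C=O | intermediate
6 | (S)-tert-butyldimethyl[(2-methylbut-3-yn-1-yl)oxy]silane | C#C[C@H](C)CO[Si](C)(C)C(C)(C)C | intermediate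
7 | dimethyl[(1E,3S)-4-[(tert-butyldimethylsilyl)oxy]-2,3-dimethylbut-1-en-1-yl]alane | C[Al](C)/C=C(\C)[C@H](C)CO[Si](C)(C)C(C)(C)C | intermediate
8 | 4-[(1E,3S)-4-[(tert-butyldimethylsilyl)oxy]-2,3-dimethylbut-1-en-1-yl]-2-methoxyphenyl pivalate | COc1cc(/C=C(\C)[C@H](C)CO[Si](C)(C)C(C)(C)C)ccc1OC(=O)C(C)(C)C | intermediate
9 | 4-[(1E,3S)-4-hydroxy-2,3-dimethylbut-1-en-1-yl]-2-methoxyphenyl pivalate | COc1cc(/C=C(\C)[C@H](C)CO)ccc1OC(=O)C(C)(C)C | intermediate
10 | 4-[(2S,3S)-3-[(2R)-1-hydroxypropan-2-yl]-3-methyloxiran-2-yl]-2-methoxyphenyl pivalate | OC[C@@H](C)[C@]1(C)O[C@H]1c1ccc(OC(=O)C(C)(C)C)c(OC)c1 | intermediate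
11 | 4-[(2S,3S)-3-methyl-3-[(2S)-1-oxopropan-2-yl]oxiran-2-yl]-2-methoxyphenyl pivalate | O=C[C@@H](C)[C@]1(C)O[C@H]1c1ccc(OC(=O)C(C)(C)C)c(OC)c1 | intermediate
12 | [3-methoxy-4-(pivaloyloxy)phenyl]magnesium chloride (LiCl complex) | COc1cc([Mg]Cl)ccc1OC(=O)C(C)(C)C | intermediate
13 | [3-methoxy-4-(pivaloyloxy)phenyl]titanium triisopropoxide | COc1cc([Ti](OC(C)C)(OC(C)C)OC(C)C)ccc1OC(=O)C(C)(C)C | intermediate
14 | 4-[(1R,2R)-1-hydroxy-2-[(2S,3S)-3-[3-methoxy-4-(pivaloyloxy)phenyl]-2-methyloxiran-2-yl]propyl]-2-methoxyphenyl pivalate | O[C@@H](c1ccc(OC(=O)C(C)(C)C)c(OC)c1)[C@@H](C)[C@]1(C)O[C@H]1c1ccc(OC(=O)C(C)(C)C)c(OC)c1 | intermediate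
15 | (2R,3S,4R,5R)-2,5-bis[3-methoxy-4-(pivaloyloxy)phenyl]-3,4-dimethyloxolan-3-ol | COc1cc([C@H]2O[C@@H](c3ccc(OC(=O)C(C)(C)C)c(OC)c3)[C@@H](C)[C@]2(C)O)ccc1OC(=O)C(C)(C)C | intermediate
16 | (2R,3S,4R,5R)-2,5-bis(4-hydroxy-3-methoxyphenyl)-3,4-dimethyloxolan-3-ol | COc1cc([C@H]2O[C@@H](c3ccc(O)c(OC)c3)[C@@H](C)[C@]2(C)O)ccc1O | target

**Count.** Total steps: 10. Longest linear sequence: 9 (steps 2 to 10, from 3).

**Steps most likely to fail**

Step 9 (key step). The aryl transfer may show poor facial selectivity at the aldehyde, or the oxirane may ionise or rearrange (Meinwald shift) before the hydroxyl closes the ring, which would erode C5 or C2. The fallback sets out from 10 and rejoins the route at 15. Oxidation of 10 (TEMPO (cat.), NaOCl (cat.), NaClO2, MeCN/phosphate buffer) should give the epoxy acid F1. On acidification (CSA, CH2Cl2) its carboxyl group should open the oxirane at C2 with inversion to give the hydroxy lactone F2. After deprotonation of the tertiary hydroxyl with iPrMgCl·LiCl, addition of 12 (THF, −40 °C) to the lactone carbonyl forms the aryl–C5 bond and should give the lactol F3 as an anomeric mixture. Ionic hydrogenation (Et3SiH, BF3·OEt2, CH2Cl2, −78 °C) of the aryl-stabilised oxocarbenium ion should deliver hydride to the face opposite the C4 methyl and the C2 aryl group, so that C5 is set by the ring and not by acyclic induction, giving 15.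

Step 8. The β,γ-epoxy aldehyde may epimerise at its α-carbon or undergo β-elimination with opening of the oxirane during oxidation, concentration or storage. The fallback sets out from 9 and rejoins the route at 14; it reverses the order so that no aldehyde ever carries the oxirane. Oxidation of 9 (Dess–Martin periodinane, NaHCO3, CH2Cl2, 0 °C) should give the β,γ-unsaturated aldehyde F4. Addition of 13 at −78 °C (Felkin–Anh, alkenyl group as the large substituent) should give the alkenyl carbinol F5. The Shi epoxidation of step 7, with the same L-fructose-derived ketone, is then run on F5 and should give 14, which closes to 15 under the acid treatment of step 9.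

Step 7. Oxygen transfer may occur with insufficient facial selectivity if the allylic stereocentre is mismatched with the ketone, the aryl pivalate may be hydrolysed at pH 10.5, or the product may cyclise through its own primary hydroxyl. The fallback sets out from 8 and rejoins the route at 10; the oxirane is introduced on the silyl ether by a metal-oxo catalyst in a two-phase system that keeps the substrate away from aqueous base. Jacobsen–Katsuki epoxidation of 8 ([N,N′-bis(3,5-di-tert-butylsalicylidene)-1,2-cyclohexanediaminato]manganese chloride, trivalent manganese, 5 mol %; NaOCl, 4-phenylpyridine N-oxide, CH2Cl2/H2O, 0 °C) should give the epoxy silyl ether F6. The catalyst antipode is to be chosen by converting a sample to 15, since the facial sense for this alkene class is not assigned here. Buffered fluoride (TBAF, AcOH, THF, 0 °C) then liberates 10, which is oxidised at once as in step 8.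

**Further compounds**
F1 | step 9 | (2S)-2-[(2S,3S)-3-[3-methoxy-4-(pivaloyloxy)phenyl]-2-methyloxiran-2-yl]propanoic acid | OC(=O)[C@@H](C)[C@]1(C)O[C@H]1c1ccc(OC(=O)C(C)(C)C)c(OC)c1
F2 | step 9 | 4-[(2R,3S,4S)-3-hydroxy-3,4-dimethyl-5-oxooxolan-2-yl]-2-methoxyphenyl pivalate | COc1cc([C@H]2OC(=O)[C@@H](C)[C@]2(C)O)ccc1OC(=O)C(C)(C)C
F3 | step 9 | 4-[(2R,3S,4S)-3,5-dihydroxy-5-[3-methoxy-4-(pivaloyloxy)phenyl]-3,4-dimethyloxolan-2-yl]-2-methoxyphenyl pivalate (both anomers) | COc1cc([C@H]2OC(O)(c3ccc(OC(=O)C(C)(C)C)c(OC)c3)[C@@H](C)[C@]2(C)O)ccc1OC(=O)C(C)(C)C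
F4 | step 8 | 4-[(1E,3S)-2,3-dimethyl-4-oxobut-1-en-1-yl]-2-methoxyphenyl pivalate | COc1cc(/C=C(\C)[C@H](C)C=O)ccc1OC(=O)C(C)(C)C
F5 | step 8 | 4-[(1R,2S,3E)-1-hydroxy-4-[3-methoxy-4-(pivaloyloxy)phenyl]-2,3-dimethylbut-3-en-1-yl]-2-methoxyphenyl pivalate | O[C@@H](c1ccc(OC(=O)C(C)(C)C)c(OC)c1)[C@@H](C)/C(C)=C/c1ccc(OC(=O)C(C)(C)C)c(OC)c1
F6 | step 7 | 4-[(2S,3S)-3-[(2R)-1-[(tert-butyldimethylsilyl)oxy]propan-2-yl]-3-methyloxiran-2-yl]-2-methoxyphenyl pivalate | CC(C)(C)[Si](C)(C)OC[C@@H](C)[C@]1(C)O[C@H]1c1ccc(OC(=O)C(C)(C)C)c(OC)c1
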